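**Retrosynthetic overview**

- The senecioate ester is put on last (Steglich) onto alcohol 16. Quinone ring A (C1–C4) comes from a 1,4-epoxy-1,4-dihydronaphthalene by isomerisation and para-oxidation.
- The C1–C8a and C4–C4a bonds are made together by an intramolecular [4+2] addition of a 3-substituted furan (C1–C4, its oxygen becoming the C1 oxygen) to a 3,6-dioxygenated aryne (C4a≡C8a of ring B).
- Enabling feature: the phenol oxygen on C8 and the oxygen on the side-chain carbon C1' (attached to C2) lie on the same flank of the C8a–C1 bond (path O–C8–C8a–C1–C2–C1'–O). A removable O–Si–O–Si–O strap between them lets the furan reach the aryne in one orientation only, and later masks O8 during the oxidation.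
- Ring order: ring B is bought (2-iodoisovanillin); the key step closes ring A as an oxygen-bridged ring (plus a temporary ten-membered strap ring); ring A is then aromatised and oxidised, and the strap removed. The stereocentre comes from Brown allylation of 3-furaldehyde.

Key step: step 6

Remark: target locants are used for all intermediates (C1 carbonyl next to C2 with the side chain, C4 carbonyl, C5 methoxy, C8 hydroxyl, C1' carbinol carbon); the two bridgehead carbons of 13 are left without configuration because either furan face may react and both centres vanish in step 7.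

**Route**

Step 1
Reactants: 1 furan-3-carbaldehyde
Product: 2 (1S)-1-(furan-3-yl)but-3-en-1-ol
Conditions: (−)-Ipc2B(allyl) (1 M in pentane), Et2O, −78 °C; then NaOH, H2O2, 0 to 23 °C
Reagents that add atoms: (−)-B-allyldiisopinocampheylborane, C=CCB([C@@H]1C[C@@H]2C[C@H]([C@H]1C)C2(C)C)[C@@H]1C[C@@H]2C[C@H]([C@H]1C)C2(C)C
Why: Brown allylation through a closed chair transition state; the (−)-reagent (from (+)-α-pinene) should deliver allyl to the aldehyde face that gives the (S)-carbinol, as it does with benzaldehyde.

Step 2
Reactants: 2 (1S)-1-(furan-3-yl)but-3-en-1-ol; 3 2-methylbut-2-ene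
Product: 4 (1S)-1-(furan-3-yl)-4-methylpent-3-en-1-ol
Conditions: second-generation Grubbs catalyst RuCl2(=CHPh)(H2IMes)(PCy3) (3 mol %), 3 as co-solvent, CH2Cl2, 40 °C, sealed tube
Reagents that add atoms: none
Why: Olefin cross-metathesis of a terminal alkene with excess 2-methylbut-2-ene is the standard way to install a prenyl terminus; the free alcohol and the furan are tolerated and the stereocentre is not touched.

Step 3
Reactants: 5 3-hydroxy-2-iodo-4-methoxybenzaldehyde (2-iodoisovanillin)
Product: 6 3-formyl-2-iodo-6-methoxyphenyl trifluoromethanesulfonate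
Conditions: Tf2O, pyridine, CH2Cl2, 0 °C
Reagents that add atoms: triflic anhydride, O=S(=O)(OS(=O)(=O)C(F)(F)F)C(F)(F)F
Why: O-sulfonylation of a phenol; it places the leaving group next to the iodide so that the two carbons that will become C4a and C8a are marked unambiguously.

Step 4
Reactants: 6 3-formyl-2-iodo-6-methoxyphenyl trifluoromethanesulfonate
Product: 8 3-hydroxy-2-iodo-6-methoxyphenyl trifluoromethanesulfonate, via aryl formate 7 (not isolated)
Conditions: mCPBA, CH2Cl2, 23 °C; then Et3N, MeOH, 0 °C
Reagents that add atoms: mCPBA, OOC(=O)c1cccc(Cl)c1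
Why: Baeyer–Villiger oxidation in which the methoxy group para to the formyl group should favour aryl migration; the formate is then cleaved by mild methanolysis that leaves the triflate and the iodide alone.

Step 5
Reactants: 4 (1S)-1-(furan-3-yl)-4-methylpent-3-en-1-ol; 8 3-hydroxy-2-iodo-6-methoxyphenyl trifluoromethanesulfonate
Product: 10 3-[(3-{[(1S)-1-(furan-3-yl)-4-methylpent-3-en-1-yl]oxy}-1,1,3,3-tetraisopropyldisiloxanyl)oxy]-2-iodo-6-methoxyphenyl trifluoromethanesulfonate, via chlorodisiloxanyl ether 9 (not isolated)
Conditions: 4 added slowly to TIPDSCl2 (3 equiv), imidazole, CH2Cl2, 0 °C; excess dichlorodisiloxane removed under high vacuum; then 8, imidazole, DMAP (cat.), CH2Cl2, 23 °C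
Reagents that add atoms: 1,3-dichloro-1,1,3,3-tetraisopropyldisiloxane (TIPDSCl2), CC(C)[Si](Cl)(C(C)C)O[Si](Cl)(C(C)C)C(C)C
Why: Stepwise silyl ether formation; the hindered secondary alcohol should take one Si–Cl of the excess reagent and the phenol the remaining one, giving the unsymmetrical strap without touching C1'.

Step 6
Reactants: 10 disiloxane-tethered iodo triflate
Product: 13 5-methoxy-1,4-dihydro-1,4-epoxynaphthalene in which the C8 oxygen and the oxygen of the C2 substituent CH(O–)(CH2CH=CMe2) (C1', S) are bridged by Si(iPr)2–O–Si(iPr)2, via arylmagnesium chloride 11 (not isolated), via aryne 12 (not isolated)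
Conditions: Me3SiCH2MgCl (1.5 equiv), THF (0.005 M), −78 to 23 °C
Reagents that add atoms: none
Why: Iodine–magnesium exchange at the iodide flanked by the two oxygens gives 11, which loses MgCl(OTf) to the 3,6-dioxygenated aryne 12; the pendant furan then adds across the strained triple bond in an intramolecular [4+2] cycloaddition that forms the C1–C8a and C4–C4a bonds together. The closest known reaction type is the silicon-tethered intramolecular benzyne–furan Diels–Alder reaction, with the aryne generated from an ortho-iodoaryl triflate by a silylmethyl Grignard reagent. Two rings close: the oxygen-bridged ring A (a 7-oxabicyclo[2.2.1]heptadiene) by the [4+2] addition itself, and a ten-membered strap ring (C8, C8a, C1, C2, C1', O, Si, O, Si, O) that follows from the tether. The two new bridgehead stereocentres are cis by the geometry of the bicycle, and their sense relative to C1' need not be controlled because both carbons become sp2 in step 7, while C1' itself is untouched. The selectivity that matters is the orientation of the unsymmetrical furan on an aryne whose two flanking alkoxy groups give no electronic bias: by simple models, with the substituted furan carbon next to C8a the two strap oxygens are about 3.5 Å apart and easily spanned, whereas the reverse orientation would need more than the fully extended O–Si–O–Si–O chain (about 5.4 Å) can reach. High dilution and the weakly nucleophilic Grignard reagent should keep intermolecular capture of 12 behind the intramolecular trap.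

Step 7
Reactants: 13 strapped 1,4-epoxy-1,4-dihydronaphthalene
Product: 15 8-O,1'-O-(1,1,3,3-tetraisopropyldisiloxane-1,3-diyl)-bridged 8-hydroxy-2-[(1S)-1-hydroxy-4-methylpent-3-en-1-yl]-5-methoxynaphthalene-1,4-dione, via 1-naphthol 14 (not isolated)
Conditions: Cu(OTf)2 (5 mol %), ClCH2CH2Cl, 23 °C; short silica pad, concentrate; then (KSO3)2NO, KH2PO4, acetone/H2O, 0 to 23 °C
Reagents that add atoms: potassium nitrosodisulfonate (Fremy's salt), [K+].[K+].[O]N(S(=O)(=O)[O-])S(=O)(=O)[O-]
Why: Lewis-acid isomerisation of a 7-oxabenzonorbornadiene to a 1-naphthol (ionisation of a bridge C–O bond to an allylic, benzylic cation, then proton loss) followed by Teuber oxidation at the free para position C4; O8 stays silylated so ring B is inert, and either naphthol regioisomer would converge on the same quinone.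

Step 8
Reactants: 15 strapped quinone
Product: 16 8-hydroxy-2-[(1S)-1-hydroxy-4-methylpent-3-en-1-yl]-5-methoxynaphthalene-1,4-dione
Conditions: HF·pyridine, pyridine, THF, 0 to 23 °C
Reagents that add atoms: none
Why: Fluoride cleavage of both Si–O bonds of the disiloxane under buffered conditions that should spare the quinone, the prenyl group and the configuration at C1'.

Step 9
Reactants: 16 8-hydroxy-2-[(1S)-1-hydroxy-4-methylpent-3-en-1-yl]-5-methoxynaphthalene-1,4-dione; 17 3-methylbut-2-enoic acid
Product: 18 (1S)-1-(8-hydroxy-5-methoxy-1,4-dioxo-1,4-dihydronaphthalen-2-yl)-4-methylpent-3-en-1-yl 3-methylbut-2-enoate (target, CNP0299347.1)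
Conditions: DCC, DMAP (cat.), CH2Cl2, 0 to 23 °C
Reagents that add atoms: none
Why: Steglich esterification; the C8 hydroxyl is held in a hydrogen bond to the C1 carbonyl and is far less nucleophilic, so only the secondary alcohol should be acylated, with no bond to C1' broken.

**Compound list**

1 | furan-3-carbaldehyde | O=Cc1ccoc1 | starting material
2 | (1S)-1-(furan-3-yl)but-3-en-1-ol | C=CC[C@H](O)c1ccoc1 | intermediate
3 | 2-methylbut-2-ene | CC=C(C)C | starting material
4 | (1S)-1-(furan-3-yl)-4-methylpent-3-en-1-ol | CC(C)=CC[C@H](O)c1ccoc1 | intermediate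
5 | 3-hydroxy-2-iodo-4-methoxybenzaldehyde | COc1ccc(C=O)c(I)c1O | starting material
6 | 3-formyl-2-iodo-6-methoxyphenyl trifluoromethanesulfonate | COc1ccc(C=O)c(I)c1OS(=O)(=O)C(F)(F)F | intermediate
7 | 3-(formyloxy)-2-iodo-6-methoxyphenyl trifluoromethanesulfonate | COc1ccc(OC=O)c(I)c1OS(=O)(=O)C(F)(F)F | intermediate
8 | 3-hydroxy-2-iodo-6-methoxyphenyl trifluoromethanesulfonate | COc1ccc(O)c(I)c1OS(=O)(=O)C(F)(F)F | intermediate
9 | 1-chloro-3-{[(1S)-1-(furan-3-yl)-4-methylpent-3-en-1-yl]oxy}-1,1,3,3-tetraisopropyldisiloxane | CC(C)=CC[C@H](O[Si](C(C)C)(C(C)C)O[Si](Cl)(C(C)C)C(C)C)c1ccoc1 | intermediate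
10 | 3-[(3-{[(1S)-1-(furan-3-yl)-4-methylpent-3-en-1-yl]oxy}-1,1,3,3-tetraisopropyldisiloxanyl)oxy]-2-iodo-6-methoxyphenyl trifluoromethanesulfonate | COc1ccc(O[Si](C(C)C)(C(C)C)O[Si](C(C)C)(C(C)C)O[C@@H](CC=C(C)C)c2ccoc2)c(I)c1OS(=O)(=O)C(F)(F)F | intermediate
11 | arylmagnesium chloride of 10 (MgCl in place of I) | COc1ccc(O[Si](C(C)C)(C(C)C)O[Si](C(C)C)(C(C)C)O[C@@H](CC=C(C)C)c2ccoc2)c([Mg]Cl)c1OS(=O)(=O)C(F)(F)F | intermediate
12 | 3-methoxy-6-(disiloxanyloxy)benzyne carrying the tethered furyl carbinol | COC1=CC=C(O[Si](C(C)C)(C(C)C)O[Si](C(C)C)(C(C)C)O[C@@H](CC=C(C)C)c2ccoc2)C#C1 | intermediate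
13 | disiloxane-strapped 5-methoxy-1,4-dihydro-1,4-epoxynaphthalene (C8–O and C1'–O bridged; C1' S; bridgeheads cis, sense open) | COc1ccc2c3c1C4OC3C(=C4)[C@H](CC=C(C)C)O[Si](C(C)C)(C(C)C)O[Si](C(C)C)(C(C)C)O2 | intermediate
14 | disiloxane-strapped 5-methoxy-1-naphthol (C8–O and C1'–O bridged; C1' S) | COc1ccc2c3c1ccc(c3O)[C@H](CC=C(C)C)O[Si](C(C)C)(C(C)C)O[Si](C(C)C)(C(C)C)O2 | intermediate
15 | disiloxane-strapped 5-methoxy-1,4-naphthoquinone (C8–O and C1'–O bridged; C1' S) | COc1ccc2c3c1C(=O)C=C(C3=O)[C@H](CC=C(C)C)O[Si](C(C)C)(C(C)C)O[Si](C(C)C)(C(C)C)O2 | intermediate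
16 | 8-hydroxy-2-[(1S)-1-hydroxy-4-methylpent-3-en-1-yl]-5-methoxynaphthalene-1,4-dione | COc1ccc(O)c2c1C(=O)C=C([C@H](CC=C(C)C)O)C2=O | intermediate
17 | 3-methylbut-2-enoic acid | CC(C)=CC(=O)O | starting material
18 | (1S)-1-(8-hydroxy-5-methoxy-1,4-dioxo-1,4-dihydronaphthalen-2-yl)-4-methylpent-3-en-1-yl 3-methylbut-2-enoate | COc1ccc(O)c2c1C(=O)C=C([C@H](CC=C(C)C)OC(=O)C=C(C)C)C2=O | target

**Totals**

Total step count: 9. Longest linear sequence: 7 steps (steps 1, 2, 5, 6, 7, 8, 9; the arene branch 3, 4, 5, 6, 7, 8, 9 is equally long).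

**Steps most likely to fail**

Step 6. The long strap may allow trapping of the aryne in both furan orientations, or the aryne may be captured intermolecularly (by the Grignard reagent or another furan) before the ten-membered closure. The fallback sets out from 4 and 8 and returns at 13. Alcohol 4 is treated with iPr2SiCl2 and imidazole to give the chloro(diisopropyl)silyl ether F1, which is coupled with 8 to the one-silicon tethered iodo triflate F2. The same iodine–magnesium exchange gives the arylmagnesium chloride F3 and the aryne F4, whose cycloaddition must close an eight-membered strap ring and can do so in one orientation only, giving the silylene-bridged cycloadduct F5. One silicon cannot bridge O8 and O1' once ring A is flat, so F5 is desilylated with HF·pyridine to the diol oxabicycle F6, and this is re-bridged with TIPDSCl2 and imidazole to 13.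

Step 7. Silicon may migrate from O8 to the new peri hydroxyl at the naphthol stage (or the aryl silyl ether may hydrolyse), exposing the p-methoxyphenol ring B to the oxidant so that the wrong ring is oxidised with loss of methanol; acid ionisation at the benzylic C1'–O bond is a second danger. The fallback sets out from 14 and returns at 16. The silicon is removed on purpose with HF·pyridine to give the naphthalenetriol F7, which is oxidised with O2 and Co(salen) (divalent cobalt) in MeCN. A cobalt–dioxygen oxidant delivers oxygen only to a phenolic para C–H, which ring B lacks, so 16 should form directly.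

Step 4. In the Criegee intermediate, hydride may migrate instead of the aryl group deactivated by triflate and iodide, giving the benzoic acid; the triflate may also be lost during formate cleavage. The fallback sets out from 5 (with 9) and returns at 10. The electron-rich free phenol 5 is oxidised with mCPBA to the 3-hydroxy-2-iodo-4-methoxyphenyl formate F8, which is methanolysed to 2-iodo-4-methoxybenzene-1,3-diol F9. The less hindered hydroxyl (para to the methoxy group) is silylated with chlorodisiloxane 9 to give the mono-strapped phenol F10, and the remaining hindered hydroxyl is triflated (Tf2O, pyridine) to give 10.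

**Further compounds**

F1 | step 6 | chloro{[(1S)-1-(furan-3-yl)-4-methylpent-3-en-1-yl]oxy}diisopropylsilane | CC(C)=CC[C@H](O[Si](Cl)(C(C)C)C(C)C)c1ccoc1
F2 | step 6 | 3-[({[(1S)-1-(furan-3-yl)-4-methylpent-3-en-1-yl]oxy}diisopropylsilyl)oxy]-2-iodo-6-methoxyphenyl trifluoromethanesulfonate | COc1ccc(O[Si](C(C)C)(C(C)C)O[C@@H](CC=C(C)C)c2ccoc2)c(I)c1OS(=O)(=O)C(F)(F)F
F3 | step 6 | arylmagnesium chloride of F2 (MgCl in place of I) | COc1ccc(O[Si](C(C)C)(C(C)C)O[C@@H](CC=C(C)C)c2ccoc2)c([Mg]Cl)c1OS(=O)(=O)C(F)(F)F
F4 | step 6 | aryne from F3 | COC1=CC=C(O[Si](C(C)C)(C(C)C)O[C@@H](CC=C(C)C)c2ccoc2)C#C1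
F5 | step 6 | diisopropylsilylene-bridged 5-methoxy-1,4-dihydro-1,4-epoxynaphthalene (C8–O and C1'–O bridged; C1' S) | COc1ccc2c3c1C4OC3C(=C4)[C@H](CC=C(C)C)O[Si](C(C)C)(C(C)C)O2
F6 | step 6 | 2-[(1S)-1-hydroxy-4-methylpent-3-en-1-yl]-5-methoxy-1,4-dihydro-1,4-epoxynaphthalen-8-ol | COc1ccc(O)c2c1C1OC2C(=C1)[C@H](CC=C(C)C)O
F7 | step 7 | 2-[(1S)-1-hydroxy-4-methylpent-3-en-1-yl]-5-methoxynaphthalene-1,8-diol | COc1ccc(O)c2c(O)c(ccc12)[C@H](CC=C(C)C)O
F8 | step 4 | 3-hydroxy-2-iodo-4-methoxyphenyl formate | COc1ccc(OC=O)c(I)c1O
F9 | step 4 | 2-iodo-4-methoxybenzene-1,3-diol | COc1ccc(O)c(I)c1O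
F10 | step 4 | 3-[(3-{[(1S)-1-(furan-3-yl)-4-methylpent-3-en-1-yl]oxy}-1,1,3,3-tetraisopropyldisiloxanyl)oxy]-2-iodo-6-methoxyphenol | COc1ccc(O[Si](C(C)C)(C(C)C)O[Si](C(C)C)(C(C)C)O[C@@H](CC=C(C)C)c2ccoc2)c(I)c1O
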